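The runs are simulated for substances that don't exist; the scatter is artificial.

Thursday's and Friday's runs, both at 55 °C, were charged with 23 mM and 34 mM of solid substrate, yet at 60.0 h they read 15% and 16% of target.

| flask | solid substrate | reagent | temperature | remark | time |
|---|---|---|---|---|---|
| Thursday's | 23 mM | 23 mM | 55 °C | run made earlier |  |
| Sunday's | 23 mM | 52 mM | 82 °C | run made earlier |  |
| Friday's | 34 mM | 34.5 mM | 55 °C | run made earlier |  |
| alder | 23 mM | 34.5 mM | 90 °C |  | 12 h |
| elm | 23 mM | 34.5 mM | 60 °C |  | 12 h |
| birch | 23 mM | 34.5 mM | 105 °C |  | 12 h |
| larch | 23 mM | 34.5 mM | 75 °C |  | 12 h |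

| run | time / h | target / % |
|---|---|---|
| Thursday's | 4.00 | 2 |
| Thursday's | 12.0 | 0 |
| Thursday's | 15.0 | 0 |
| Thursday's | 30.0 | 5 |
| Thursday's | 50.0 | 13 |
| Thursday's | 60.0 | 15 |
| Sunday's | 0.667 | 0 |
| Sunday's | 2.00 | 0 |
| Sunday's | 3.00 | 2 |
| Sunday's | 5.00 | 8 |
| Sunday's | 8.00 | 17 |
| Sunday's | 10.0 | 25 |
| Friday's | 5.00 | 5 |
| Friday's | 8.00 | 0 |
| Friday's | 15.0 | 0 |
| Friday's | 30.0 | 5 |
| Friday's | 60.0 | 16 |

(scatter of a reading: 1.5 percentage points)

- the flask with the highest amount of target, in percent of the solid substrate charged ("all alike" if they lie within 1.5 percentage points) (alder / elm / birch / larch / all alike)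
- final target, as a percentage of the solid substrate charged, in alder
- final target, as a percentage of the solid substrate charged, in elm
- final target, as a percentage of the solid substrate charged, in birch
- final target, as a percentage of the solid substrate charged, in larch

- percentages count the solid substrate that a species holds: one side product B counts as two
- solid, in amounts per volume of the solution: solid substrate
- the numbers in the tables scatter with a standard deviation of 1.5 percentage points
- reactions considered so far: starting material + reagent -> intermediate; intermediate -> target; intermediate -> side product A; starting material + target -> side product B; solid substrate <-> starting material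
- at the start none of the solid substrate is in solution
- what has only dissolved of solid substrate counts as not reacted

*What do those two runs show?* Target in percent, y, read alike within the scatter while solid charge S and reagent charge R rose together.

*Then y is the constant. Why introduce anything else?* The two runs cannot separate them. I assume that the dissolved amount follows solubility, not the size of the heap, so that at fixed temperature and time target in mM follows R. That makes the quantity to carry G = yS/R, the delivered share: the part of the reagent charge sitting in target.

*Its ceiling?* In the asked flasks 23 mM of solid substrate, the limiting reagent, meets 34.5 mM of reagent. Each target holds one reagent, so G stops at 66.7%.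

*Values?* Thursday's run gives 15.0% at 60.0 h, Friday's 15.8%. Sunday's run, at 82 °C, gives the delivered share 11.1% at 10.0 h.

*And your commitment?* Alder is hotter than Sunday's run and runs longer, so as an estimate I take Sunday's G as its floor, y above 16.6%. For elm I expect near zero: Thursday's run, at 55 °C against elm's 60 °C, read 0% at 12.0 h. Assuming G climbs with temperature at fixed charges and time, I put birch first, as the hottest flask.

The forecast names birch, with 29% in alder, 1% in elm, 48% in birch and 11% in larch, and adds: “Selectivity outside the tested range is uncertain.”

The flasks give 41.1% in alder, 1.91% in elm, 56.1% in birch and 14.2% in larch, so birch leads, and alder stands above my floor. Birch delivers G = 37.4%, which is 3.37 times Sunday's value and below the ceiling.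

    starting material + reagent → intermediate (k = 16.8 /M/h, Ea = 57.0 kJ/mol)
    intermediate → target (k = 0.485 /h, Ea = 107 kJ/mol)
    intermediate → side product A (k = 0.00927 /h, Ea = 124 kJ/mol)
    starting material + target → side product B (k = 2.35 /M/h, Ea = 94.0 kJ/mol)
    solid substrate ⇌ starting material, rate k5*(cs5 - [starting material]) while solid is left; crystals form when [starting material] > cs5 (solubility = 7.60 mM, k = 0.227 /h)
    (constants at 90 °C)

Birch has not come to rest at 12.0 h: 25.4% solid substrate and 7.04% starting material stand beside 57.5% of the reagent charge. At ten times the time, 120 h, birch holds 78.9% target, so G reaches 52.6%, still below the ceiling of 66.7%. Solid substrate is then at 0%, side product B has gone from 7.60% to 19.0%, and reagent stands at 39.7% of its charge.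

For the neighbour like birch with 14 mM of solid substrate, keeping birch's G gives y = 92.2%. The computed value is 85.9%, a G of 34.9%, with solid substrate at 0%.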